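The data stem from a simulated flask from invented constants; the scatter is artificial.

- The closed, stirred vessel turns starting material into open intermediate and that into target, with partner charged beside them; what counts is the open intermediate standing at the end of each flask.

| flask | starting material | partner | temperature | remark | time |
|---|---|---|---|---|---|
| amber | 1.5 M | 1.3 M | 20 °C | run made earlier |  |
| beta | 1.0 M | 1.30 M | 20 °C |  | 3.0 h |
| alpha | 1.0 M | 1.30 M |  | at 20 °C until 50 min, from then on at −20 °C | 3.0 h |
| epsilon | 1.0 M | 1.30 M | 0 °C |  | 3.0 h |
| zeta | 1.0 M | 1.30 M | −20 °C |  | 3.0 h |

- amber (time / min: open intermediate / %, target / %, starting material / %): 1.33: 13.6, 0.5, 86.0; 2.50: 23.3, 1.1, 74.4; 4.00: 31.3, 3.4, 62.7; 6.00: 36.5, 12.0, 49.4; 10.0: 37.7, 25.2, 32.7; 20.0: 30.2, 52.6, 15.7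

(each reading ± 0.5 percentage points)

1. the best flask by amount of open intermediate, in percent of the starting material charged; "all alike" if 1.5 percentage points covers them all (beta / alpha / epsilon / zeta / all alike)
2. amount of open intermediate at the end, in percent of the starting material charged, beta
3. amount of open intermediate at the end, in percent of the starting material charged, alpha
4. amount of open intermediate at the end, in percent of the starting material charged, epsilon
5. amount of open intermediate at the end, in percent of the starting material charged, zeta

- the earlier runs do not show what temperature does; that part of a forecast is a guess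
- a reading or a percentage of target counts all its forms, free or not
- a reading of starting material is of its free form alone

- The amber run reads best through the fraction left, not the fraction made. At 10.0 min, 32.7% left gives 0.112 min⁻¹: this is the fall constant, ln(charged/left) divided by time, an apparent first-order constant.
- One objection is that the new flasks hold less starting material than amber. But amber's own reading at 1.33 min gives 0.113 min⁻¹, so the constant holds while the amount falls to a third, and a smaller charge should not move it.
- A second objection stands. At 20.0 min the constant predicts 10.7% left, yet 15.7% was read, 5 percentage points higher against a scatter of 0.5 points, so the constant serves the early fall and not the tail.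
- Open intermediate is made from starting material, so in these closed flasks one minus the fraction left is its ceiling.
- Between 10.0 min and 20.0 min, amber's target gains at a drain constant of 0.0807 min⁻¹. This is a reading of one stretch, since target starts with an induction, perhaps waiting on [partner]. Even so, beta has 12.9 drain lifetimes after that stretch, so beta should end low.
- The cold flasks rest on a guess. A guessed factor of 2 to 3 per 10 degrees gives a slowing of 16.0 to 81.0 from amber to zeta and puts zeta's ceiling anywhere from 71.6% down to 22.0%, so the ceiling has to enter the estimate.
- This reckoning commits to the steeper guess. Epsilon, slowed by 9.00, then has 2.24 fall lifetimes and 1.61 drain lifetimes, and its ceiling of 89.3% stands above zeta's 22.0%, so epsilon should end above zeta.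
- The forecast differs: it gives 0.5% for beta, 2% for alpha, 16% for epsilon and 35% for zeta, and names zeta as best, since there “intermediate sits near its maximum”.
- The flasks end with 1.85% in beta, 9.59% in alpha, 16.6% in epsilon and 6.09% in zeta, so the best is epsilon.

    2 second intermediate → homo product (k = 0.00110 M⁻¹ min⁻¹, Ea = 77.0 kJ mol⁻¹)
    partner → second intermediate (k = 0.0140 min⁻¹, Ea = 80.0 kJ mol⁻¹)
    open intermediate + second intermediate → target (k = 0.0250 M⁻¹ min⁻¹, Ea = 62.0 kJ mol⁻¹)
    starting material + target ⇌ idle adduct, settled at all times (K = 0.700 M⁻¹, ΔH = −26.0 kJ mol⁻¹)
    starting material ⇌ open intermediate (K = 3.80, k = 0.00810 min⁻¹, Ea = 89.0 kJ mol⁻¹, ΔH = 12.0 kJ mol⁻¹)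
    starting material → decomposition product (k = 3.60 × 10⁻⁵ min⁻¹, Ea = 99.0 kJ mol⁻¹)
    crystals ⇌ target, rate k7*(cs7 - [target]) while solid is left; crystals form when [target] > cs7 (solubility = 0.420 M, k = 1.50 min⁻¹)
    (constants at 0 °C)

- Zeta ends with 94% of its starting material still free. Its fall constant is therefore 3.70 × 10⁻⁴ min⁻¹, slower than amber's 0.112 min⁻¹ by a factor of 302, and its ceiling of 6.44% stands just above its 6.09% of open intermediate. Epsilon repeated at −15 °C keeps 86%, which gives a fall constant of 8.61 × 10⁻⁴ min⁻¹ and a ceiling of 14.4%, and that flask holds 12.1% of open intermediate.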